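**Plan**
Retrosynthesis first removes the benzyl group and the 5- and 7-O-methyl groups, then cuts ring C at O1–C2 and C2–C3 (C2 is a one-carbon unit from DMF) to leave a 2,4,6-trihydroxy-3-methoxyphenyl benzyl ketone.
Ring A is cut at C4a–C8a: the oxygens on C5, C7 and C8a are 1,3,5 to one another and C4a carries the acyl carbon C4, the pattern of a Claisen-folded 3,5,7-triketo ester; the C6 methoxyl travels in the open chain as its 4-methoxyl.
The chain is cut at chain C6–C7 (diketo ester trianion plus an arylacetic Weinreb amide) and at chain C4–C5 (dianion of methyl 4-methoxyacetoacetate plus an acetyl donor).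
Forward order: ring B fragment from 2,3-dihydroxybenzaldehyde, chain assembly, ring A by Claisen closure, ring C by one-carbon insertion, equilibration to the 6-methoxy isomer, methylation, debenzylation.
The target has no stereocentre; the labile methoxy-bearing carbon of the chain becomes aromatic C6.

Key step: step 8

Assumption: under equilibrating alkoxide the 5,7-dihydroxy-6-methoxyisoflavone is taken to be favoured over its 8-methoxy isomer, as in Wessely–Moser rearrangements of 5,7,8-oxygenated chromones.

**Step 1**
Reactants: 1 2,3-dihydroxybenzaldehyde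
Product: 2 3-(benzyloxy)-2-hydroxybenzaldehyde
Conditions: NaH (2.2 equiv), DMSO, 20 °C; BnBr (1.0 equiv); then aq. HCl
Reagents that add atoms: benzyl bromide, BrCc1ccccc1
Why: In the dianion the 3-phenoxide is not conjugated with the formyl group and is the more nucleophilic oxygen, so one equivalent of benzyl bromide should give the 3-benzyl ether (regioselective Williamson etherification of a catechol aldehyde dianion).

**Step 2**
Reactants: 2 3-(benzyloxy)-2-hydroxybenzaldehyde
Product: 3 3-(benzyloxy)-2-methoxybenzaldehyde
Conditions: MeI, K2CO3, DMF, 25 °C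
Reagents that add atoms: iodomethane, CI
Why: Williamson methylation of the chelated 2-hydroxyl of a salicylaldehyde with K2CO3 and iodomethane is routine.

**Step 3**
Reactants: 3 3-(benzyloxy)-2-methoxybenzaldehyde
Product: 5 2-(3-benzyloxy-2-methoxyphenyl)acetonitrile, via vinyl formamide 4 (not isolated)
Conditions: TosMIC, KOt-Bu, DME, −45 °C; then MeOH, reflux
Reagents that add atoms: tosylmethyl isocyanide (TosMIC), Cc1ccc(cc1)S(=O)(=O)C[N+]#[C-]
Why: Van Leusen reductive cyanation: the TosMIC anion adds to the aldehyde, the oxazoline opens to the N-(1-tosylvinyl)formamide, and methanolysis removes the formyl group as methyl formate and expels sulfinate to leave the one-carbon-homologated nitrile, a reaction established for electron-rich aromatic aldehydes.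

**Step 4**
Reactants: 5 2-(3-benzyloxy-2-methoxyphenyl)acetonitrile
Product: 6 2-(3-benzyloxy-2-methoxyphenyl)acetic acid
Conditions: KOH, EtOH–H2O, reflux; then aq. HCl
Reagents that add atoms: water, O; potassium hydroxide, [K+].[OH-]
Why: Alkaline hydrolysis of an arylacetonitrile to the arylacetic acid is standard and leaves both aryl ethers untouched.

**Step 5**
Reactants: 6 2-(3-benzyloxy-2-methoxyphenyl)acetic acid
Product: 8 2-(3-benzyloxy-2-methoxyphenyl)-N-methoxy-N-methylacetamide, via acyl imidazolide 7 (not isolated)
Conditions: CDI, CH2Cl2, 20 °C; then MeNHOMe·HCl, 20 °C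
Reagents that add atoms: N,O-dimethylhydroxylamine hydrochloride, CNOC.Cl
Why: Activation of the acid as its acyl imidazolide and aminolysis with N,O-dimethylhydroxylamine is the standard Weinreb amide synthesis; the amide is chosen because its tetrahedral adduct with a carbanion survives until work-up.

**Step 6**
Reactants: 9 methyl 4-methoxy-3-oxobutanoate (methyl 4-methoxyacetoacetate); 10 N-methoxy-N-methylacetamide
Product: 11 methyl 4-methoxy-3,5-dioxohexanoate
Conditions: LiN(i-Pr)2 (2.2 equiv), THF, −78 to 0 °C; then 10, −78 to 0 °C; then cold aq. HCl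
Reagents that add atoms: none
Why: γ-Acylation of a β-keto ester dianion: the second deprotonation occurs at the methoxy-bearing C4, the more reactive carbanion, and the chelated Weinreb adduct releases the diketone only on acidic work-up, so neither over-addition nor quenching of the dianion by the product should occur.

**Step 7**
Reactants: 11 methyl 4-methoxy-3,5-dioxohexanoate; 8 2-(3-benzyloxy-2-methoxyphenyl)-N-methoxy-N-methylacetamide
Product: 12 methyl 8-(3-benzyloxy-2-methoxyphenyl)-4-methoxy-3,5,7-trioxooctanoate
Conditions: 11 (1.4 equiv), LiN(i-Pr)2 (3.3 equiv per 11), THF, −78 to 0 °C; then 8, −78 to −20 °C; then cold aq. HCl to pH 4; crude product used at once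
Reagents that add atoms: none
Why: Acylation of a 3,5-diketo ester trianion at its terminal methyl: C2 and C4 are deprotonated first, the third deprotonation gives the least stabilized C6 carbanion, which is the reacting site, and the Weinreb adduct keeps the new ketone masked until the cold acidic quench; the trianion is used in excess to offset proton transfer from the benzylic CH2 of the amide.

**Step 8**
Reactants: 12 methyl 8-(3-benzyloxy-2-methoxyphenyl)-4-methoxy-3,5,7-trioxooctanoate
Product: 13 2-(3-benzyloxy-2-methoxyphenyl)-1-(2,4,6-trihydroxy-3-methoxyphenyl)ethanone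
Conditions: Mg(OMe)2 (5 equiv), MeOH, 20 to 50 °C, N2; then 1 M HCl, 0 °C
Reagents that add atoms: none
Why: Mg(OMe)2 should convert 12 into a magnesium-chelated polyenolate in which the three ketones are enolized and the methyl ester is the only carbonyl left electrophilic. Chain carbon C6, between the C5 and C7 carbonyls, attacks the ester carbon C1, methoxide leaves and the resulting 2-acylcyclohexane-1,3,5-trione enolizes to the aromatic ring, so the new bond is C4a–C8a of the target and the 4-methoxyl of the chain becomes the C6 methoxyl. This is the intramolecular Claisen (Dieckmann-type) condensation known for 3,5,7-triketo esters under strong base or magnesium alkoxide. Ring A closes in the 6-exo-trig mode. No stereocentre is formed, and the labile C4 centre of the chain is lost on aromatization. The step needs Claisen folding to win over aldol folding (C2 onto the C7 ketone to a resorcylate, or C8 onto the C3 ketone) and over O-cyclization to pyranones; full enolization and chelation of the ketones by magnesium, which leaves only the ester carbonyl electrophilic, is what should secure this.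

**Step 9**
Reactants: 13 2-(3-benzyloxy-2-methoxyphenyl)-1-(2,4,6-trihydroxy-3-methoxyphenyl)ethanone
Product: 14 3-(3-benzyloxy-2-methoxyphenyl)-5,7-dihydroxy-8-methoxy-4H-chromen-4-one
Conditions: BF3·OEt2, DMF, 50 °C; then MsCl, DMF, 80 °C; then H2O
Reagents that add atoms: N,N-dimethylformamide, CN(C)C=O
Why: Vilsmeier-type aminomethylenation of the boron-chelated deoxybenzoin at its benzylic CH2 by the DMF–MsCl adduct, attack of an ortho hydroxyl on the enaminone carbon and loss of dimethylamine close ring C (the standard BF3·OEt2/DMF/MsCl isoflavone synthesis); closure is expected mainly through the hydroxyl next to the methoxyl, the other being held in the difluoroboron chelate, and any 6-methoxy isomer 15 formed beside 14 is carried on unseparated because step 10 converts 14 into 15.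

**Step 10**
Reactants: 14 3-(3-benzyloxy-2-methoxyphenyl)-5,7-dihydroxy-8-methoxy-4H-chromen-4-one
Product: 15 3-(3-benzyloxy-2-methoxyphenyl)-5,7-dihydroxy-6-methoxy-4H-chromen-4-one
Conditions: NaOMe (5 equiv), anhydrous MeOH, reflux, N2; then AcOH
Reagents that add atoms: none
Why: Wessely–Moser-type isomerization, known for 5,7-dihydroxy-8-methoxyisoflavones in alkali: methoxide adds to C2, ring C opens to the phenoxide, rotation about the C4–C4a bond brings the former 5-oxygen to C2, and reclosure with loss of methoxide should give the 6-methoxy isomer with the more stable 5,6,7-oxygenation pattern, while anhydrous conditions keep the ring-opened formyl ketone from being cleaved to formate.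

**Step 11**
Reactants: 15 3-(3-benzyloxy-2-methoxyphenyl)-5,7-dihydroxy-6-methoxy-4H-chromen-4-one
Product: 16 3-(3-benzyloxy-2-methoxyphenyl)-5,6,7-trimethoxy-4H-chromen-4-one
Conditions: Me2SO4 (excess), K2CO3, acetone, reflux
Reagents that add atoms: dimethyl sulfate, COS(=O)(=O)OC
Why: Exhaustive Williamson methylation: the 7-hydroxyl reacts quickly and the chelated 5-hydroxyl under prolonged reflux with excess dimethyl sulfate, as is usual for 5-hydroxyisoflavones, and the chromone ring is stable to K2CO3 in acetone.

**Step 12**
Reactants: 16 3-(3-benzyloxy-2-methoxyphenyl)-5,6,7-trimethoxy-4H-chromen-4-one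
Product: 17 3-(3-hydroxy-2-methoxyphenyl)-5,6,7-trimethoxy-4H-chromen-4-one (CNP0105642.0)
Conditions: H2 (1 atm), Pd/C (10% Pd on carbon), EtOAc–MeOH, 20 °C
Reagents that add atoms: none
Why: Hydrogenolysis of an aryl benzyl ether over palladium on carbon at one atmosphere is faster than reduction of the chromone C2–C3 double bond, so the reaction is stopped once the benzyl ether is consumed.

**Compound list**
1 | 2,3-dihydroxybenzaldehyde | O=Cc1cccc(O)c1O | starting material
2 | 3-(benzyloxy)-2-hydroxybenzaldehyde | O=Cc1cccc(OCc2ccccc2)c1O | intermediate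
3 | 3-(benzyloxy)-2-methoxybenzaldehyde | O=Cc1cccc(OCc2ccccc2)c1OC | intermediate
4 | N-[2-(3-benzyloxy-2-methoxyphenyl)-1-(4-methylphenylsulfonyl)ethenyl]formamide (alkene geometry not defined; formed in the flask in step 3) | O=CNC(=Cc1cccc(OCc2ccccc2)c1OC)S(=O)(=O)c1ccc(C)cc1 | intermediate
5 | 2-(3-benzyloxy-2-methoxyphenyl)acetonitrile | N#CCc1cccc(OCc2ccccc2)c1OC | intermediate
6 | 2-(3-benzyloxy-2-methoxyphenyl)acetic acid | OC(=O)Cc1cccc(OCc2ccccc2)c1OC | intermediate
7 | 2-(3-benzyloxy-2-methoxyphenyl)-1-(imidazol-1-yl)ethanone (formed in the flask in step 5) | O=C(Cc1cccc(OCc2ccccc2)c1OC)n1ccnc1 | intermediate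
8 | 2-(3-benzyloxy-2-methoxyphenyl)-N-methoxy-N-methylacetamide | CON(C)C(=O)Cc1cccc(OCc2ccccc2)c1OC | intermediate
9 | methyl 4-methoxy-3-oxobutanoate (methyl 4-methoxyacetoacetate) | COCC(=O)CC(=O)OC | starting material
10 | N-methoxy-N-methylacetamide | CC(=O)N(C)OC | starting material
11 | methyl 4-methoxy-3,5-dioxohexanoate (keto form drawn; enolized, C4 configurationally labile) | COC(=O)CC(=O)C(OC)C(C)=O | intermediate
12 | methyl 8-(3-benzyloxy-2-methoxyphenyl)-4-methoxy-3,5,7-trioxooctanoate (keto form drawn; enolized, C4 configurationally labile) | COC(=O)CC(=O)C(OC)C(=O)CC(=O)Cc1cccc(OCc2ccccc2)c1OC | intermediate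
13 | 2-(3-benzyloxy-2-methoxyphenyl)-1-(2,4,6-trihydroxy-3-methoxyphenyl)ethanone | O=C(Cc1cccc(OCc2ccccc2)c1OC)c1c(O)cc(O)c(OC)c1O | intermediate
14 | 3-(3-benzyloxy-2-methoxyphenyl)-5,7-dihydroxy-8-methoxy-4H-chromen-4-one | O=c1c(-c2cccc(OCc3ccccc3)c2OC)coc2c(OC)c(O)cc(O)c12 | intermediate
15 | 3-(3-benzyloxy-2-methoxyphenyl)-5,7-dihydroxy-6-methoxy-4H-chromen-4-one | O=c1c(-c2cccc(OCc3ccccc3)c2OC)coc2cc(O)c(OC)c(O)c12 | intermediate
16 | 3-(3-benzyloxy-2-methoxyphenyl)-5,6,7-trimethoxy-4H-chromen-4-one | COc1cc2occ(-c3cccc(OCc4ccccc4)c3OC)c(=O)c2c(OC)c1OC | intermediate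
17 | 3-(3-hydroxy-2-methoxyphenyl)-5,6,7-trimethoxy-4H-chromen-4-one | COc1cc2occ(-c3cccc(O)c3OC)c(=O)c2c(OC)c1OC | target

**Step count**
Total: 12 steps. Longest linear sequence: 11 steps (steps 1 to 5, then 7 to 12); step 6 is the short branch.

**Steps most likely to fail**

Step 8. The chain may fold in the aldol sense or cyclize through oxygen instead of undergoing Claisen closure, and methoxide may fragment the polyketone by retro-Claisen cleavage. The fallback sets out from nitrile 5 and builds the same ketone by a Houben–Hoesch acylation. Nitrile 5 and commercial 2-methoxybenzene-1,3,5-triol (COc1c(O)cc(O)cc1O) are treated with ZnCl2 and HCl gas in Et2O at 0 °C. The triol is symmetric, so only one ring position is available, and the product should be 2-(3-benzyloxy-2-methoxyphenyl)-1-(2,4,6-trihydroxy-3-methoxyphenyl)ethaniminium chloride F1. Hydrolysis of this salt in hot water returns to the route at 13.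

Step 10. The equilibration may stop short or lie on the wrong side, and the ring-opened intermediate may lose its formyl carbon. The fallback replaces equilibration by separation and recycling. It sets out from 14: after step 9, 15 is separated from 14 by chromatography or crystallization and taken on to step 11. Isomer 14 is heated with aqueous NaOH in EtOH, the classical alkaline degradation of an isoflavone, in which hydroxide adds at C2 and formate is lost. This returns deoxybenzoin 13, which is passed through step 9 again, so the route is rejoined at 13 and then 15. No new compound is made (F0).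

Step 7. Proton transfer from the benzylic position of the amide to the trianion may take the place of C-acylation, and the triketo ester may cyclize during work-up. The fallback moves the bond formation to chain C4–C5, with the aryl-side ketone masked. It sets out from nitrile 5 and from 9.
- A Blaise reaction of 5 (Zn, methyl bromoacetate, THF, reflux; then aq. HCl) should give methyl 4-(3-benzyloxy-2-methoxyphenyl)-3-oxobutanoate F2.
- Ketalization with ethylene glycol (TsOH catalyst, toluene, water removal) should give methyl 2-[2-(3-benzyloxy-2-methoxybenzyl)-1,3-dioxolan-2-yl]acetate F3.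
- Saponification with LiOH in THF–H2O should give 2-[2-(3-benzyloxy-2-methoxybenzyl)-1,3-dioxolan-2-yl]acetic acid F4.
- CDI should convert F4 into 2-[2-(3-benzyloxy-2-methoxybenzyl)-1,3-dioxolan-2-yl]-1-(imidazol-1-yl)ethanone F5.
- F5 is added to an excess of the dianion of 9 (LiN(i-Pr)2, THF, −78 °C) and should give methyl 6-[2-(3-benzyloxy-2-methoxybenzyl)-1,3-dioxolan-2-yl]-4-methoxy-3,5-dioxohexanoate F6.
- Brief treatment of F6 with dilute aqueous HCl in THF at 20 °C removes the ketal and returns to the route at 12.

**Further compounds**
F1 | step 8 | 2-(3-benzyloxy-2-methoxyphenyl)-1-(2,4,6-trihydroxy-3-methoxyphenyl)ethaniminium chloride | [Cl-].[NH2+]=C(Cc1cccc(OCc2ccccc2)c1OC)c1c(O)cc(O)c(OC)c1O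
F2 | step 7 | methyl 4-(3-benzyloxy-2-methoxyphenyl)-3-oxobutanoate | COC(=O)CC(=O)Cc1cccc(OCc2ccccc2)c1OC
F3 | step 7 | methyl 2-[2-(3-benzyloxy-2-methoxybenzyl)-1,3-dioxolan-2-yl]acetate | COC(=O)CC1(Cc2cccc(OCc3ccccc3)c2OC)OCCO1
F4 | step 7 | 2-[2-(3-benzyloxy-2-methoxybenzyl)-1,3-dioxolan-2-yl]acetic acid | OC(=O)CC1(Cc2cccc(OCc3ccccc3)c2OC)OCCO1
F5 | step 7 | 2-[2-(3-benzyloxy-2-methoxybenzyl)-1,3-dioxolan-2-yl]-1-(imidazol-1-yl)ethanone | O=C(CC1(Cc2cccc(OCc3ccccc3)c2OC)OCCO1)n1ccnc1
F6 | step 7 | methyl 6-[2-(3-benzyloxy-2-methoxybenzyl)-1,3-dioxolan-2-yl]-4-methoxy-3,5-dioxohexanoate (C4 configurationally labile) | COC(=O)CC(=O)C(OC)C(=O)CC1(Cc2cccc(OCc3ccccc3)c2OC)OCCO1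
F0 | step 10 | none | none
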